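## Analysis of the target

The target, 2-(3-hydroxy-4-methoxyphenyl)-3-methoxy-5-(3-methylbut-2-enyl)-1-benzofuran-6-ol (16), is a 2-arylbenzofuran. Ring A is the benzo ring (C3a, C4, C5, C6, C7, C7a), ring B the furan (O1, C2, C3) and ring C the aryl group on C2. Ring A carries a free hydroxyl at C6 and a prenyl group at C5, ring B a methoxy group at C3, and ring C a hydroxyl meta and a methoxy para to C2. There is no stereocentre and the prenyl alkene ends in two methyl groups, so the problem is one of regiochemistry and of telling four oxygen atoms apart. The sensitive parts are the prenyl group ortho to the C6 phenol (it closes to a chroman under acid and does not survive hydrogenation), the C3 methoxy group (an enol ether on an electron-rich furan) and the two oxidizable phenols. The hard points are therefore to place the prenyl group on C5 and not on C7, to build ring B with oxygen on C3, and to free the phenols at the end without acid. The strategy rests on C3 and C3a: C3 is at the oxidation level of a carboxyl carbon, and C3a is ortho to O1 and para to the C6 oxygen, the most reactive open carbon of a resorcinol diether. The C3–C3a bond can thus be made by intramolecular acylation of ring A, while C5, meta to C3a, carries a bromine that marks the place of the prenyl group.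

## Retrosynthetic reasoning

**16 to 15.** The two phenolic O–H bonds are traced back to the O–Si bonds of bis(triisopropylsilyl) ether 15. Silicon is chosen because its removal is neither acidic nor reductive, so the ortho-prenyl phenol and the C3 enol ether are not endangered in the last step.

**15 to 13 and 14.** The bond between C5 and the prenyl CH2 is cut, giving aryl bromide 13 and prenylstannane 14. This keeps the acid-labile prenyl group out of every acidic step, and the bromine, set in the first step on a bought arene, defines C5. The forward coupling must transfer the prenyl group without allylic transposition and leave the silyl ethers alone.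

**13 to 12.** The O–CH3 bond at C3 is cut; 13 is the enol methyl ether of benzofuranone 12. The forward step must alkylate the enolate on oxygen. That is favoured because O-alkylation makes ring B aromatic, whereas C-alkylation would have to occur at the crowded, aryl-bearing C2.

**12 to 10.** This is the central disconnection. The C3–C3a bond is cut, opening ring B to the α-aryloxy arylacetic acid 10, which reacts through its mixed anhydride 11. The cut is made here because C3a is the innately nucleophilic carbon of ring A, and because 10 already holds O1, C2 and ring C and is assembled from two halves by a plain ether formation. The forward step must acylate C3a and not C7, and must close the ring before the activated acid decarbonylates.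

**10 to 8 to 7.** The silyl groups of 10 are traced back to the free phenols of 8 (through the persilylated ester 9), and the three O–H bonds of 8 to the three ester groups of 7. The acyl groups serve the assembly but cannot be carried further: aryl esters would deactivate ring A towards acylation and would migrate under the enolate chemistry of step 9.

**7 to 2 and 6.** The O1–C2 ether bond is cut, giving bromophenol 2 and α-bromo ester 6. The only free hydroxyl of 2 is the one that becomes O1, and the bromide of 6 is benzylic and α to an ester, so the displacement is fast under mild base.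

**6 to 3, and 2 to 1.** The C–Br bond of 6 comes from radical bromination of 5, whose acetate and methyl ester come from 4 and acid 3. The C–Br bond of 2 comes from bromination of monobenzoate 1 para to its free hydroxyl; the benzoate differentiates the two resorcinol oxygens from the start.

## Alternatives that were turned down

**Alternative 1:** Ring A is built instead of bought, by disconnecting C4–C5 and C3a–C7a in a Diels–Alder sense. The diene 1-methoxy-7-methyl-1,3-bis(trimethylsilyloxy)octa-1,3,6-triene (A1), which carries the prenyl chain on its terminal carbon, would add to methyl propiolate (A2). Loss of the methoxy group and of the silyl groups would aromatize the adduct to methyl 2,4-dihydroxy-5-(3-methylbut-2-enyl)benzoate (A3).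
- For: the prenyl group is at C5 by construction, the polarization of A1 and A2 fixes the orientation, and neither tin nor palladium is needed. On prenyl regiochemistry this is stronger than the chosen route, which depends on a late coupling at a hindered bromide.
- Against: A3 is only ring A with a carboxyl carbon on C3a. O1–C2, C2–C3, ring C and the C3 methyl ether remain to be made, with the acid-sensitive prenyl group and a free ortho phenol already present. A second ring-forming strategy is therefore needed on top, and the sequence becomes clearly longer. A1 also needs a prenylated β-keto ester and a double silylation, and a substituent on the diene terminus slows the cycloaddition.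
- Comparison: the chosen strategy buys ring A with its oxygens in place, spends its key step on ring B, and accepts one palladium coupling in exchange.

**Alternative 2:** Ring B is cut at C2–C3 instead of C3–C3a. The precursor would be N,N-diethyl-4-(methoxymethoxy)-2-{[4-methoxy-3-(methoxymethoxy)phenyl]methoxy}-5-(3-methylbut-2-enyl)benzamide (A4). A lithium amide base removes a proton from its O–CH2 group, the carbanion attacks the neighbouring amide carbon and closes ring B, and the 3-oxidobenzofuran is methylated on oxygen in the same flask. The product is 3-methoxy-6-(methoxymethoxy)-2-[4-methoxy-3-(methoxymethoxy)phenyl]-5-(3-methylbut-2-enyl)-1-benzofuran (A5).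
- For: the closure is anionic, so no acylium ion exists that could decarbonylate. The carbonyl carbon is already on C3a, so there is no C3a versus C7 question. Cyclization and methylation are one operation. As a ring closure it is at least as dependable as the chosen key step, probably more so.
- Against: the acetal protecting groups that withstand the base must be removed from A5 by acid, the very conditions under which an ortho-prenyl phenol cyclizes onto its alkene and the C3 enol ether suffers. A4 must carry the prenyl group before the closure, so the regioselective prenylation of a 2,4-dioxygenated benzamide is left unsolved. The α-oxy benzylic carbanion can also undergo Wittig rearrangement, and the benzylic-allylic CH2 of the prenyl group is a second acidic site.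
- Comparison: the chosen strategy gives up some certainty in the closure. In return its precursor 10 comes from three bought pieces, the deprotection uses fluoride, and the bromine fixes C5 from step 1.

**Alternative 3:** Ring A is made by a polyketide-type aromatization that forms C3a–C4. The precursor would be 6-[3-(methoxymethylidene)-6-methyl-2-oxohept-5-enyl]-2,2-dimethyl-4H-1,3-dioxin-4-one (A6). A tertiary amine enolizes the masked 3,5-dioxo chain, the α-carbon of the dioxinone (future C3a) adds to the methoxymethylidene carbon (future C4), methoxide leaves, and tautomerization gives 7-hydroxy-2,2-dimethyl-6-(3-methylbut-2-enyl)-4H-1,3-benzodioxin-4-one (A7).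
- For: the prenyl group is introduced at an aliphatic stage and ends on C5 without doubt, and the conditions are mild. A7 is formed with its oxygens already differentiated (C7a–O and the carboxyl tied in the acetonide, C6–OH free). On that point it is stronger than the chosen route, which needs a protecting-group exchange in steps 6 and 7.
- Against: A6 is a sensitive polycarbonyl compound that takes several steps to make, including a C-prenylation with O-alkylation and dialkylation problems and a methoxymethylenation. Like A3, A7 is only ring A: opening the acetonide, attaching ring C, closing ring B and methylating C3–O still follow, most naturally through a compound such as A4 with the drawbacks noted above.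
- Comparison: the chosen route is much shorter and puts its risk into one step. It offers a defined bromine marker in place of de novo control of the prenyl position.

Key step: step 8

Remark: the target has no stereocentre. C2 of compounds 6 to 12 is a stereocentre that is carried as the racemate and becomes trigonal in step 9. Compounds 1, 3 and 14 are taken as purchasable.

## Route

**Step 1**
Reactants: 1 3-hydroxyphenyl benzoate (resorcinol monobenzoate)
Product: 2 2-bromo-5-hydroxyphenyl benzoate
Conditions: Br2 (1.0 equiv), AcOH, 15 °C to rt
Reagents that add atoms: bromine, BrBr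
Why: Electrophilic aromatic bromination; the free hydroxyl is the stronger donor and directs para, the carbon between the two oxygens is shielded, and the benzoate tempers the ring so that monobromination can be held.

**Step 2**
Reactants: 3 2-(3-hydroxy-4-methoxyphenyl)acetic acid (homoisovanillic acid)
Product: 4 methyl 2-(3-hydroxy-4-methoxyphenyl)acetate
Conditions: MeOH, H2SO4 (cat.), reflux
Reagents that add atoms: methanol, CO
Why: Fischer esterification of an unhindered arylacetic acid in excess methanol; the phenol is inert under these conditions.

**Step 3**
Reactants: 4 methyl 2-(3-hydroxy-4-methoxyphenyl)acetate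
Product: 5 methyl 2-(3-acetoxy-4-methoxyphenyl)acetate
Conditions: Ac2O, pyridine (solvent), rt
Reagents that add atoms: acetic anhydride, CC(=O)OC(C)=O
Why: O-Acylation of the phenol; the acetate removes the phenolic O–H and lowers the electron density of ring C before the radical bromination.

**Step 4**
Reactants: 5 methyl 2-(3-acetoxy-4-methoxyphenyl)acetate
Product: 6 methyl 2-(3-acetoxy-4-methoxyphenyl)-2-bromoacetate (racemic)
Conditions: NBS, AIBN (cat.), PhCF3, 80 °C
Reagents that add atoms: N-bromosuccinimide, O=C1CCC(=O)N1Br
Why: Wohl–Ziegler bromination; the only weak C–H bond is the one that is both benzylic and α to the ester, and the non-polar radical conditions disfavour ionic ring bromination. The labile bromide is used without long storage.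

**Step 5**
Reactants: 2 2-bromo-5-hydroxyphenyl benzoate; 6 methyl 2-(3-acetoxy-4-methoxyphenyl)-2-bromoacetate
Product: 7 methyl 2-(3-acetoxy-4-methoxyphenyl)-2-[3-(benzoyloxy)-4-bromophenoxy]acetate (racemic)
Conditions: K2CO3, acetone, rt
Reagents that add atoms: none
Why: Williamson ether synthesis; the phenoxide of 2 displaces a bromide that is benzylic and α to an ester, which is fast enough at room temperature to outrun acyl transfer between the aryl esters, and 6 has no β-hydrogen for elimination.

**Step 6**
Reactants: 7 methyl 2-(3-acetoxy-4-methoxyphenyl)-2-[3-(benzoyloxy)-4-bromophenoxy]acetate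
Product: 8 2-(4-bromo-3-hydroxyphenoxy)-2-(3-hydroxy-4-methoxyphenyl)acetic acid (racemic)
Conditions: LiOH (excess), THF–MeOH–H2O, rt, degassed; then 1 M HCl; benzoic acid removed by trituration or chromatography
Reagents that add atoms: lithium hydroxide, [Li+].[OH-]
Why: Saponification of the two aryl esters and the methyl ester in one operation; the diaryl-type ether and the aryl bromide are inert to hydroxide, and epimerization at the α-carbon is irrelevant in a racemate.

**Step 7**
Reactants: 8 2-(4-bromo-3-hydroxyphenoxy)-2-(3-hydroxy-4-methoxyphenyl)acetic acid
Product: 10 2-[4-bromo-3-(triisopropylsilyloxy)phenoxy]-2-[4-methoxy-3-(triisopropylsilyloxy)phenyl]acetic acid (racemic), via triisopropylsilyl ester 9 (not isolated)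
Conditions: TIPSCl (3.5 equiv), imidazole, DMF, rt; then THF–1 M aq. HCl, rt
Reagents that add atoms: chlorotriisopropylsilane, CC(C)[Si](Cl)(C(C)C)C(C)C
Why: Silylation of both phenols and the carboxyl group, then selective acid hydrolysis of the silyl ester; a silyl carboxylate is far more labile than an aryl triisopropylsilyl ether, which tolerates dilute aqueous acid.

**Step 8**
Reactants: 10 2-[4-bromo-3-(triisopropylsilyloxy)phenoxy]-2-[4-methoxy-3-(triisopropylsilyloxy)phenyl]acetic acid
Product: 12 5-bromo-2-[4-methoxy-3-(triisopropylsilyloxy)phenyl]-6-(triisopropylsilyloxy)-1-benzofuran-3(2H)-one (racemic), via mixed trifluoroacetic anhydride 11 (not isolated)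
Conditions: (CF3CO)2O (2–3 equiv), CH2Cl2, 0 °C to rt, Ar; cold aqueous work-up
Reagents that add atoms: none
Why: Intramolecular Friedel–Crafts acylation: the anhydride converts acid 10 into mixed anhydride 11, whose carbonyl carbon, activated by the trifluoroacetate leaving group and by the trifluoroacetic acid released, is attacked by ring A, and loss of a proton from the arenium ion gives ketone 12. The closest known reaction type is the cyclization of aryloxyacetic acids to benzofuran-3(2H)-ones under acidic dehydrating conditions. Ring B closes in a 5-exo-trig manner at the anhydride carbonyl, the C=O bond staying outside the new five-membered ring while the C3a–C7a bond of the arene becomes part of it. No new stereocentre is formed; C2 is the racemic α-carbon of 10 and becomes trigonal in step 9. The selectivity needed is acylation at C3a and not at C7: both are ortho to the ether oxygen, but C3a is para to the C6 silyloxy group and open, whereas C7 lies between the two oxygens and under the triisopropylsilyl group. The C5 bromine is meta to C3a and lowers its reactivity only slightly, and ring C cannot reach the carbonyl carbon in a ring of reasonable size. The covalent mixed anhydride at low temperature, without a strong Lewis acid, is chosen so that ring closure runs ahead of decarbonylation of a free α-aryloxy acylium ion. The product is kept under argon and used directly because its enol is readily oxidized at C2.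

**Step 9**
Reactants: 12 5-bromo-2-[4-methoxy-3-(triisopropylsilyloxy)phenyl]-6-(triisopropylsilyloxy)-1-benzofuran-3(2H)-one
Product: 13 5-bromo-3-methoxy-2-[4-methoxy-3-(triisopropylsilyloxy)phenyl]-6-(triisopropylsilyloxy)-1-benzofuran
Conditions: (CH3O)2SO2, K2CO3, dry acetone, rt to 40 °C, Ar, degassed
Reagents that add atoms: dimethyl sulfate, COS(=O)(=O)OC
Why: O-Alkylation of an enolate with a hard methylating agent; attack through oxygen makes ring B aromatic, while C-methylation would have to occur at the hindered, aryl-substituted C2, and the aryl silyl ethers are stable to dry carbonate.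

**Step 10**
Reactants: 13 5-bromo-3-methoxy-2-[4-methoxy-3-(triisopropylsilyloxy)phenyl]-6-(triisopropylsilyloxy)-1-benzofuran; 14 tributyl(3-methylbut-2-en-1-yl)stannane
Product: 15 3-methoxy-2-[4-methoxy-3-(triisopropylsilyloxy)phenyl]-5-(3-methylbut-2-en-1-yl)-6-(triisopropylsilyloxy)-1-benzofuran
Conditions: Pd(PPh3)4 (cat.), DMF, 100 °C, degassed
Reagents that add atoms: none
Why: Stille coupling; zerovalent palladium inserts into the C5–Br bond, the allyl group is transferred from tin, and reductive elimination from the allylpalladium intermediate at its less substituted terminus gives the linear prenyl arene. The conditions are neutral and free of fluoride, so both silyl ethers and the enol ether persist.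

**Step 11**
Reactants: 15 3-methoxy-2-[4-methoxy-3-(triisopropylsilyloxy)phenyl]-5-(3-methylbut-2-en-1-yl)-6-(triisopropylsilyloxy)-1-benzofuran
Product: 16 2-(3-hydroxy-4-methoxyphenyl)-3-methoxy-5-(3-methylbut-2-en-1-yl)-1-benzofuran-6-ol (target)
Conditions: TBAF, AcOH, THF, 0 °C
Reagents that add atoms: none
Why: Fluoride-induced cleavage of the two aryl silyl ethers; buffering with acetic acid protonates the phenoxides at once, and the medium is never acidic enough to cyclize the prenyl group onto the C6 hydroxyl.

## Compound list

1 | 3-hydroxyphenyl benzoate (resorcinol monobenzoate) | O=C(Oc1cccc(O)c1)c1ccccc1 | starting material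
2 | 2-bromo-5-hydroxyphenyl benzoate | O=C(Oc1cc(O)ccc1Br)c1ccccc1 | intermediate
3 | 2-(3-hydroxy-4-methoxyphenyl)acetic acid (homoisovanillic acid) | COc1ccc(CC(=O)O)cc1O | starting material
4 | methyl 2-(3-hydroxy-4-methoxyphenyl)acetate | COC(=O)Cc1ccc(OC)c(O)c1 | intermediate
5 | methyl 2-(3-acetoxy-4-methoxyphenyl)acetate | COC(=O)Cc1ccc(OC)c(OC(C)=O)c1 | intermediate
6 | methyl 2-(3-acetoxy-4-methoxyphenyl)-2-bromoacetate (racemic) | COC(=O)C(Br)c1ccc(OC)c(OC(C)=O)c1 | intermediate
7 | methyl 2-(3-acetoxy-4-methoxyphenyl)-2-[3-(benzoyloxy)-4-bromophenoxy]acetate (racemic) | COC(=O)C(Oc1ccc(Br)c(OC(=O)c2ccccc2)c1)c1ccc(OC)c(OC(C)=O)c1 | intermediate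
8 | 2-(4-bromo-3-hydroxyphenoxy)-2-(3-hydroxy-4-methoxyphenyl)acetic acid (racemic) | OC(=O)C(Oc1ccc(Br)c(O)c1)c1ccc(OC)c(O)c1 | intermediate
9 | triisopropylsilyl 2-[4-bromo-3-(triisopropylsilyloxy)phenoxy]-2-[4-methoxy-3-(triisopropylsilyloxy)phenyl]acetate (racemic, not isolated) | CC(C)[Si](C(C)C)(C(C)C)OC(=O)C(Oc1ccc(Br)c(O[Si](C(C)C)(C(C)C)C(C)C)c1)c1ccc(OC)c(O[Si](C(C)C)(C(C)C)C(C)C)c1 | intermediate
10 | 2-[4-bromo-3-(triisopropylsilyloxy)phenoxy]-2-[4-methoxy-3-(triisopropylsilyloxy)phenyl]acetic acid (racemic) | OC(=O)C(Oc1ccc(Br)c(O[Si](C(C)C)(C(C)C)C(C)C)c1)c1ccc(OC)c(O[Si](C(C)C)(C(C)C)C(C)C)c1 | intermediate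
11 | 2-[4-bromo-3-(triisopropylsilyloxy)phenoxy]-2-[4-methoxy-3-(triisopropylsilyloxy)phenyl]acetic trifluoroacetic anhydride (racemic, not isolated) | FC(F)(F)C(=O)OC(=O)C(Oc1ccc(Br)c(O[Si](C(C)C)(C(C)C)C(C)C)c1)c1ccc(OC)c(O[Si](C(C)C)(C(C)C)C(C)C)c1 | intermediate
12 | 5-bromo-2-[4-methoxy-3-(triisopropylsilyloxy)phenyl]-6-(triisopropylsilyloxy)-1-benzofuran-3(2H)-one (racemic) | O=C1C(c2ccc(OC)c(O[Si](C(C)C)(C(C)C)C(C)C)c2)Oc2cc(O[Si](C(C)C)(C(C)C)C(C)C)c(Br)cc21 | intermediate
13 | 5-bromo-3-methoxy-2-[4-methoxy-3-(triisopropylsilyloxy)phenyl]-6-(triisopropylsilyloxy)-1-benzofuran | COc1c(-c2ccc(OC)c(O[Si](C(C)C)(C(C)C)C(C)C)c2)oc2cc(O[Si](C(C)C)(C(C)C)C(C)C)c(Br)cc12 | intermediate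
14 | tributyl(3-methylbut-2-en-1-yl)stannane | CCCC[Sn](CCCC)(CCCC)CC=C(C)C | starting material
15 | 3-methoxy-2-[4-methoxy-3-(triisopropylsilyloxy)phenyl]-5-(3-methylbut-2-en-1-yl)-6-(triisopropylsilyloxy)-1-benzofuran | COc1c(-c2ccc(OC)c(O[Si](C(C)C)(C(C)C)C(C)C)c2)oc2cc(O[Si](C(C)C)(C(C)C)C(C)C)c(CC=C(C)C)cc12 | intermediate
16 | 2-(3-hydroxy-4-methoxyphenyl)-3-methoxy-5-(3-methylbut-2-en-1-yl)-1-benzofuran-6-ol | COc1ccc(-c2oc3cc(O)c(CC=C(C)C)cc3c2OC)cc1O | target

## Step count and least certain steps

Total: 11 steps. Longest linear sequence: 10 steps (steps 2 to 11 from acid 3); step 1 is a one-step branch that joins at step 5.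

**Step 8 (key step).** The most likely failure is decarbonylation of the activated acid, because the acyl cation bears an α-aryloxy and an α-(para-methoxyaryl) group that would stabilize the cation left behind. Also possible are slow closure of the five-membered ring on a ring A that the bromine slightly deactivates, and oxidation of the product enol at C2 by air.
The fallback forms C3–C3a intermolecularly, from an acylium ion that has no α-oxygen, and closes ring B at O1–C2 instead. It sets out from acid 3 and comes back at 12.
- Acid 3 is condensed with commercial 4-bromobenzene-1,3-diol in BF3·OEt2 at 80 °C (C-acylation para to one hydroxyl and ortho to the other), which should give 1-(5-bromo-2,4-dihydroxyphenyl)-2-(3-hydroxy-4-methoxyphenyl)ethan-1-one F1.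
- TIPSCl and imidazole silylate the two phenols that are not chelated to the ketone, giving 1-[5-bromo-2-hydroxy-4-(triisopropylsilyloxy)phenyl]-2-[4-methoxy-3-(triisopropylsilyloxy)phenyl]ethan-1-one F2.
- PhNMe3Br3 in THF brominates the ketone α-carbon to racemic 2-bromo-1-[5-bromo-2-hydroxy-4-(triisopropylsilyloxy)phenyl]-2-[4-methoxy-3-(triisopropylsilyloxy)phenyl]ethan-1-one F3.
- K2CO3 in acetone closes ring B by intramolecular phenoxide displacement to give 12.

**Step 10.** The prenyl group may be delivered with allylic transposition (bond formation at the dimethyl-substituted terminus), and oxidative addition is slow at an electron-rich bromide flanked by a bulky silyloxy group, which opens the way to protodebromination. A more electron-rich catalyst such as Pd2(dba)3 with P(t-Bu)3 addresses only the second point.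
The fallback sets out from 13 and comes back at 15. Stille coupling of 13 with allyltributylstannane, which has no regiochemical ambiguity, gives 3-methoxy-2-[4-methoxy-3-(triisopropylsilyloxy)phenyl]-5-(prop-2-en-1-yl)-6-(triisopropylsilyloxy)-1-benzofuran F4. Cross-metathesis of F4 with excess 2-methylbut-2-ene and second-generation Grubbs catalyst then gives 15.

**Step 9.** Competing C-methylation at C2, autoxidation of the enolate at C2, and carbonate-induced loss of the more labile silyl group followed by methylation of the freed phenol are the likely failures.
The fallback avoids the enolate altogether; it sets out from 12 and comes back at 13. Trimethyl orthoformate and a catalytic sulfonic acid in methanol convert the ketone into racemic 5-bromo-3,3-dimethoxy-2-[4-methoxy-3-(triisopropylsilyloxy)phenyl]-6-(triisopropylsilyloxy)-2,3-dihydro-1-benzofuran F5. F5 loses methanol under the same acid to give the aromatic enol ether 13.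

**Step 7.** The hydrolysis of the hindered silyl ester may be incomplete, or, if forced, the silyl ether ortho to bromine may begin to cleave.
The fallback never forms a silyl ester; it sets out from 7 and comes back at 10.
- Catalytic K2CO3 in methanol at 0 °C removes only the two aryl esters by transesterification, giving racemic methyl 2-(4-bromo-3-hydroxyphenoxy)-2-(3-hydroxy-4-methoxyphenyl)acetate F6.
- TIPSCl and imidazole give racemic methyl 2-[4-bromo-3-(triisopropylsilyloxy)phenoxy]-2-[4-methoxy-3-(triisopropylsilyloxy)phenyl]acetate F7.
- Me3SnOH in 1,2-dichloroethane at 80 °C, followed by a dilute HCl wash, cleaves the methyl ester under near-neutral conditions to give 10.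

## Further compounds

F1 | step 8 | 1-(5-bromo-2,4-dihydroxyphenyl)-2-(3-hydroxy-4-methoxyphenyl)ethan-1-one | COc1ccc(CC(=O)c2cc(Br)c(O)cc2O)cc1O
F2 | step 8 | 1-[5-bromo-2-hydroxy-4-(triisopropylsilyloxy)phenyl]-2-[4-methoxy-3-(triisopropylsilyloxy)phenyl]ethan-1-one | COc1ccc(CC(=O)c2cc(Br)c(O[Si](C(C)C)(C(C)C)C(C)C)cc2O)cc1O[Si](C(C)C)(C(C)C)C(C)C
F3 | step 8 | 2-bromo-1-[5-bromo-2-hydroxy-4-(triisopropylsilyloxy)phenyl]-2-[4-methoxy-3-(triisopropylsilyloxy)phenyl]ethan-1-one (racemic) | COc1ccc(C(Br)C(=O)c2cc(Br)c(O[Si](C(C)C)(C(C)C)C(C)C)cc2O)cc1O[Si](C(C)C)(C(C)C)C(C)C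
F4 | step 10 | 3-methoxy-2-[4-methoxy-3-(triisopropylsilyloxy)phenyl]-5-(prop-2-en-1-yl)-6-(triisopropylsilyloxy)-1-benzofuran | COc1c(-c2ccc(OC)c(O[Si](C(C)C)(C(C)C)C(C)C)c2)oc2cc(O[Si](C(C)C)(C(C)C)C(C)C)c(CC=C)cc12
F5 | step 9 | 5-bromo-3,3-dimethoxy-2-[4-methoxy-3-(triisopropylsilyloxy)phenyl]-6-(triisopropylsilyloxy)-2,3-dihydro-1-benzofuran (racemic) | COc1ccc(C2Oc3cc(O[Si](C(C)C)(C(C)C)C(C)C)c(Br)cc3C2(OC)OC)cc1O[Si](C(C)C)(C(C)C)C(C)C
F6 | step 7 | methyl 2-(4-bromo-3-hydroxyphenoxy)-2-(3-hydroxy-4-methoxyphenyl)acetate (racemic) | COC(=O)C(Oc1ccc(Br)c(O)c1)c1ccc(OC)c(O)c1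
F7 | step 7 | methyl 2-[4-bromo-3-(triisopropylsilyloxy)phenoxy]-2-[4-methoxy-3-(triisopropylsilyloxy)phenyl]acetate (racemic) | COC(=O)C(Oc1ccc(Br)c(O[Si](C(C)C)(C(C)C)C(C)C)c1)c1ccc(OC)c(O[Si](C(C)C)(C(C)C)C(C)C)c1
A1 | alternative 1 | 1-methoxy-7-methyl-1,3-bis(trimethylsilyloxy)octa-1,3,6-triene | COC(O[Si](C)(C)C)=CC(O[Si](C)(C)C)=CCC=C(C)C
A2 | alternative 1 | methyl propiolate | C#CC(=O)OC
A3 | alternative 1 | methyl 2,4-dihydroxy-5-(3-methylbut-2-enyl)benzoate | COC(=O)c1cc(CC=C(C)C)c(O)cc1O
A4 | alternative 2 | N,N-diethyl-4-(methoxymethoxy)-2-{[4-methoxy-3-(methoxymethoxy)phenyl]methoxy}-5-(3-methylbut-2-enyl)benzamide | CCN(CC)C(=O)c1cc(CC=C(C)C)c(OCOC)cc1OCc1ccc(OC)c(OCOC)c1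
A5 | alternative 2 | 3-methoxy-6-(methoxymethoxy)-2-[4-methoxy-3-(methoxymethoxy)phenyl]-5-(3-methylbut-2-enyl)-1-benzofuran | COCOc1cc2oc(-c3ccc(OC)c(OCOC)c3)c(OC)c2cc1CC=C(C)C
A6 | alternative 3 | 6-[3-(methoxymethylidene)-6-methyl-2-oxohept-5-enyl]-2,2-dimethyl-4H-1,3-dioxin-4-one | COC=C(CC=C(C)C)C(=O)CC1=CC(=O)OC(C)(C)O1
A7 | alternative 3 | 7-hydroxy-2,2-dimethyl-6-(3-methylbut-2-enyl)-4H-1,3-benzodioxin-4-one | CC1(C)OC(=O)c2cc(CC=C(C)C)c(O)cc2O1
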